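**Retrosynthetic overview**
1. Last step: hydride cleavage of three pivalate esters (two on the hydroquinone, one on O5) releases the target.
2. Key disconnection: the C5–O bond, made together with the C3–C4 bond, in an enantioselective three-component alkenyl-acyloxylation of a terminal 1,3-diene with an E alkenyl iodide and pivalate (Pd2(dba)3 / chiral phosphoramidite). The C–O bond formation at C5 creates the only stereocentre.
3. Diene half from geranyl acetate: SeO2 allylic hydroxylation, bromide, alkynylation with 2-methylbut-3-yne-1,2-diol, furan closure by C–O bond formation (AgNO3), then oxidation and methylenation.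
4. Iodide half from 2,6-dimethylhydroquinone: bis-pivalate, benzylic bromination of one of two equivalent methyl groups, propynylation, hydrozirconation–iodination.
5. Ring order: the benzene ring is bought; the furan is the only ring built (step 9), before the fragments are joined.

In step 12, the ligand enantiomer that gives the 5R product is the one used; the first run shows which it is.

**Route**

Step 1
Reactants: 1 2,6-dimethylbenzene-1,4-diol
Product: 2 2,6-dimethyl-1,4-phenylene bis(2,2-dimethylpropanoate)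
Conditions: t-BuCOCl (3 equiv), Et3N (4 equiv), DMAP (0.2 equiv), CH2Cl2, 0 to 40 °C
Reagents that add atoms: pivaloyl chloride CC(C)(C)C(Cl)=O
Why: DMAP-catalysed O-acylation of both phenols; the hindered pivalates survive the radical, organomagnesium, zirconium and palladium steps and cannot be scrambled by the pivalate nucleophile of step 12.

Step 2
Reactants: 2 2,6-dimethyl-1,4-phenylene bis(2,2-dimethylpropanoate)
Product: 3 2-(bromomethyl)-6-methyl-1,4-phenylene bis(2,2-dimethylpropanoate)
Conditions: NBS (0.95 equiv), AIBN (5 mol%), PhCF3, 80 °C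
Reagents that add atoms: N-bromosuccinimide O=C1CCC(=O)N1Br
Why: Wohl–Ziegler radical benzylic bromination; the two methyl groups are symmetry-equivalent, so mono-bromination gives a single regioisomer, and the ester-deactivated ring resists nuclear bromination.

Step 3
Reactants: 3 2-(bromomethyl)-6-methyl-1,4-phenylene bis(2,2-dimethylpropanoate); 4 1-propynylmagnesium bromide
Product: 5 2-(but-2-yn-1-yl)-6-methyl-1,4-phenylene bis(2,2-dimethylpropanoate)
Conditions: 4 (1.3 equiv, 0.5 M in THF), CuBr·SMe2 (10 mol%), THF, −20 °C to rt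
Reagents that add atoms: none
Why: CuBr-catalysed sp–sp3 cross-coupling of an alkynyl Grignard reagent with a benzylic bromide; the weakly nucleophilic alkynylmagnesium does not attack the hindered pivalates.

Step 4
Reactants: 5 2-(but-2-yn-1-yl)-6-methyl-1,4-phenylene bis(2,2-dimethylpropanoate)
Product: 7 2-[(2E)-3-iodobut-2-en-1-yl]-6-methyl-1,4-phenylene bis(2,2-dimethylpropanoate), via alkenylzirconocene chloride 6 (not isolated)
Conditions: Cp2Zr(H)Cl (1.5 equiv), THF, 45 °C, 2 h; then I2 (1.4 equiv), 0 °C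
Reagents that add atoms: iodine II
Why: syn hydrozirconation of the 2-alkyne with Cp2Zr(H)Cl, equilibrated with a slight excess of reagent so that zirconium sits on the less hindered methyl-bearing carbon, then iodinolysis with retention gives the E alkenyl iodide (iodine trans to the arylmethyl group).

Step 5
Reactants: 8 geranyl acetate [(2E)-3,7-dimethylocta-2,6-dien-1-yl acetate]
Product: 9 (2E,6E)-8-hydroxy-3,7-dimethylocta-2,6-dien-1-yl acetate
Conditions: SeO2 (0.2 equiv), t-BuOOH (3 equiv), salicylic acid (0.1 equiv), CH2Cl2, rt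
Reagents that add atoms: tert-butyl hydroperoxide CC(C)(C)OO; selenium dioxide O=[Se]=O (catalytic oxygen carrier)
Why: SeO2-catalysed allylic oxidation (ene reaction then [2,3]-sigmatropic shift) hydroxylates the E-methyl group of the electron-rich terminal alkene with retention of alkene geometry, while the allylic acetate deactivates the other alkene.

Step 6
Reactants: 9 (2E,6E)-8-hydroxy-3,7-dimethylocta-2,6-dien-1-yl acetate
Product: 10 (2E,6E)-8-bromo-3,7-dimethylocta-2,6-dien-1-yl acetate
Conditions: CBr4 (1.2 equiv), PPh3 (1.25 equiv), CH2Cl2, 0 °C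
Reagents that add atoms: carbon tetrabromide BrC(Br)(Br)Br
Why: Appel bromination of a primary allylic alcohol (SN2 on the alkoxyphosphonium ion) keeps the position and E geometry of the alkene.

Step 7
Reactants: 11 hydroxyacetone (1-hydroxypropan-2-one); 12 ethynylmagnesium bromide
Product: 13 2-methylbut-3-yne-1,2-diol (racemic)
Conditions: 12 (2.3 equiv, 0.5 M in THF), THF, 0 °C; then 1 M HCl to pH 6
Reagents that add atoms: none
Why: 1,2-addition of an alkynyl Grignard reagent to the ketone after the first equivalent has deprotonated the hydroxyl; the new stereocentre is racemic and is erased when the furan forms in step 9.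

Step 8
Reactants: 10 (2E,6E)-8-bromo-3,7-dimethylocta-2,6-dien-1-yl acetate; 13 2-methylbut-3-yne-1,2-diol
Product: 14 (2E,6E)-11,12-dihydroxy-3,7,11-trimethyldodeca-2,6-dien-9-yn-1-yl acetate (racemic at C11)
Conditions: 13 (1.3 equiv), CuI (copper iodide, 20 mol%), K2CO3 (2 equiv), DMF, rt
Reagents that add atoms: none
Why: base-assisted formation of the copper acetylide and SN2 displacement of the primary allylic bromide gives the skipped enyne; free hydroxyls, the acetate and the alkene geometry are untouched.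

Step 9
Reactants: 14 (2E,6E)-11,12-dihydroxy-3,7,11-trimethyldodeca-2,6-dien-9-yn-1-yl acetate
Product: 16 (2E,6E)-3,7-dimethyl-8-(4-methylfuran-2-yl)octa-2,6-dien-1-yl acetate, via dihydrofuranol 15 (not isolated)
Conditions: AgNO3 (10 mol%) on silica gel, CH2Cl2, rt, dark
Reagents that add atoms: none
Why: AgNO3-catalysed 5-endo-dig hydroalkoxylation of the 3-alkyne-1,2-diol (the primary hydroxyl forms the ring C–O bond), then loss of water from the tertiary carbinol aromatises to the 2,4-disubstituted furan.

Step 10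
Reactants: 16 (2E,6E)-3,7-dimethyl-8-(4-methylfuran-2-yl)octa-2,6-dien-1-yl acetate
Product: 17 (2E,6E)-3,7-dimethyl-8-(4-methylfuran-2-yl)octa-2,6-dien-1-ol
Conditions: K2CO3 (0.3 equiv), MeOH, rt
Reagents that add atoms: none
Why: base-catalysed transesterification (methanolysis) of the allylic acetate; nothing else in the molecule is base-labile.

Step 11
Reactants: 17 (2E,6E)-3,7-dimethyl-8-(4-methylfuran-2-yl)octa-2,6-dien-1-ol
Product: 19 4-methyl-2-[(2E,6E)-2,6-dimethylnona-2,6,8-trien-1-yl]furan, via enal 18 (not isolated)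
Conditions: (COCl)2 (1.3 equiv), DMSO (2.6 equiv), CH2Cl2, −78 °C; Et3N (5 equiv), −78 to −40 °C; then Ph3P=CH2 (4 equiv, from Ph3PCH3Br and KN(SiMe3)2 in THF), −78 to 0 °C
Reagents that add atoms: methyltriphenylphosphonium bromide C[P+](c1ccccc1)(c1ccccc1)c1ccccc1.[Br-]
Why: Swern oxidation gives the E enal without isomerisation at low temperature, and Wittig methylenation in the same flask converts it into the terminal E 1,3-diene (the excess ylide covers the ammonium salt present).

Step 12
Reactants: 7 2-[(2E)-3-iodobut-2-en-1-yl]-6-methyl-1,4-phenylene bis(2,2-dimethylpropanoate); 19 4-methyl-2-[(2E,6E)-2,6-dimethylnona-2,6,8-trien-1-yl]furan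
Product: 20 2-[(2E,5R,6E,10E)-5-(2,2-dimethylpropanoyloxy)-3,7,11-trimethyl-12-(4-methylfuran-2-yl)dodeca-2,6,10-trien-1-yl]-6-methyl-1,4-phenylene bis(2,2-dimethylpropanoate)
Conditions: 19 (1.0 equiv), 7 (1.2 equiv), Pd2(dba)3 (2.5 mol%), 3,3′-diphenyl-H8-BINOL N,N-diisopropylphosphoramidite (11 mol%, antipode chosen for the 5R product), CsO2CCMe3 (2.0 equiv), Me3CCO2H (0.3 equiv), MTBE/THF 4:1, 35 °C, argon
Reagents that add atoms: cesium pivalate [Cs+].CC(C)(C)C(=O)[O-]
Why: Proposed new method: zerovalent palladium bearing the bulky chiral monodentate phosphoramidite inserts into the carbon–iodine bond of 7 with retention, the alkenylpalladium adds across the terminal C4=C5 bond of 19 with ligand-controlled facial selectivity to give a syn π-allylpalladium over C5–C7 (the E geometry of C6=C7 is kept because the fully substituted C7 terminus does not form the σ-complex), and pivalate then attacks the less hindered C5 terminus from the face opposite palladium, so the C5–O bond is made and the 5R stereocentre is created in that event while zerovalent palladium is released; pivalate is chosen because its hindered allylic ester does not re-ionise and because it cannot scramble the aryl pivalates; closest known reaction type: the Heck/Tsuji–Trost three-component carboamination of 1,3-dienes with amines and the asymmetric allylic substitution of π-allylpalladium with carboxylates, whereas an intermolecular enantioselective alkenyl-acyloxylation of a diene is not established.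

Step 13
Reactants: 20 2-[(2E,5R,6E,10E)-5-(2,2-dimethylpropanoyloxy)-3,7,11-trimethyl-12-(4-methylfuran-2-yl)dodeca-2,6,10-trien-1-yl]-6-methyl-1,4-phenylene bis(2,2-dimethylpropanoate)
Product: 21 2-[(2E,5R,6E,10E)-5-hydroxy-3,7,11-trimethyl-12-(4-methylfuran-2-yl)dodeca-2,6,10-trien-1-yl]-6-methylbenzene-1,4-diol
Conditions: LiAlH4 (6 equiv), THF, 0 °C to rt, argon; aqueous potassium sodium tartrate / Na2S2O4 work-up
Reagents that add atoms: none
Why: hydride reduction cleaves the three pivalate esters at the acyl–oxygen bond, so the C5 stereocentre is untouched, while alkenes and furan are inert; dithionite in the work-up keeps the air-sensitive hydroquinone reduced.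

**Compound list**
1 | 2,6-dimethylbenzene-1,4-diol | Cc1cc(O)cc(C)c1O | starting material
2 | 2,6-dimethyl-1,4-phenylene bis(2,2-dimethylpropanoate) | Cc1cc(OC(=O)C(C)(C)C)cc(C)c1OC(=O)C(C)(C)C | intermediate
3 | 2-(bromomethyl)-6-methyl-1,4-phenylene bis(2,2-dimethylpropanoate) | BrCc1cc(OC(=O)C(C)(C)C)cc(C)c1OC(=O)C(C)(C)C | intermediate
4 | 1-propynylmagnesium bromide | CC#C[Mg]Br | starting material
5 | 2-(but-2-yn-1-yl)-6-methyl-1,4-phenylene bis(2,2-dimethylpropanoate) | CC#CCc1cc(OC(=O)C(C)(C)C)cc(C)c1OC(=O)C(C)(C)C | intermediate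
6 | chlorobis(cyclopentadienyl)[(2E)-4-[2,5-bis(2,2-dimethylpropanoyloxy)-3-methylphenyl]but-2-en-2-yl]zirconium (not isolated) | C/C(=C\Cc1cc(OC(=O)C(C)(C)C)cc(C)c1OC(=O)C(C)(C)C)[Zr](Cl)(C1C=CC=C1)C1C=CC=C1 | intermediate
7 | 2-[(2E)-3-iodobut-2-en-1-yl]-6-methyl-1,4-phenylene bis(2,2-dimethylpropanoate) | C/C(I)=C\Cc1cc(OC(=O)C(C)(C)C)cc(C)c1OC(=O)C(C)(C)C | intermediate
8 | geranyl acetate, (2E)-3,7-dimethylocta-2,6-dien-1-yl acetate | CC(C)=CCC/C(C)=C/COC(C)=O | starting material
9 | (2E,6E)-8-hydroxy-3,7-dimethylocta-2,6-dien-1-yl acetate | OC/C(C)=C/CC/C(C)=C/COC(C)=O | intermediate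
10 | (2E,6E)-8-bromo-3,7-dimethylocta-2,6-dien-1-yl acetate | BrC/C(C)=C/CC/C(C)=C/COC(C)=O | intermediate
11 | hydroxyacetone, 1-hydroxypropan-2-one | CC(=O)CO | starting material
12 | ethynylmagnesium bromide | C#C[Mg]Br | starting material
13 | 2-methylbut-3-yne-1,2-diol (racemic) | C#CC(C)(O)CO | intermediate
14 | (2E,6E)-11,12-dihydroxy-3,7,11-trimethyldodeca-2,6-dien-9-yn-1-yl acetate (racemic at C11) | CC(O)(CO)C#CC/C(C)=C/CC/C(C)=C/COC(C)=O | intermediate
15 | (2E,6E)-8-(4-hydroxy-4-methyl-4,5-dihydrofuran-2-yl)-3,7-dimethylocta-2,6-dien-1-yl acetate (racemic, not isolated) | CC1(O)COC(C/C(C)=C/CC/C(C)=C/COC(C)=O)=C1 | intermediate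
16 | (2E,6E)-3,7-dimethyl-8-(4-methylfuran-2-yl)octa-2,6-dien-1-yl acetate | Cc1coc(C/C(C)=C/CC/C(C)=C/COC(C)=O)c1 | intermediate
17 | (2E,6E)-3,7-dimethyl-8-(4-methylfuran-2-yl)octa-2,6-dien-1-ol | Cc1coc(C/C(C)=C/CC/C(C)=C/CO)c1 | intermediate
18 | (2E,6E)-3,7-dimethyl-8-(4-methylfuran-2-yl)octa-2,6-dienal (not isolated) | Cc1coc(C/C(C)=C/CC/C(C)=C/C=O)c1 | intermediate
19 | 4-methyl-2-[(2E,6E)-2,6-dimethylnona-2,6,8-trien-1-yl]furan | C=C/C=C(\C)CC/C=C(\C)Cc1cc(C)co1 | intermediate
20 | 2-[(2E,5R,6E,10E)-5-(2,2-dimethylpropanoyloxy)-3,7,11-trimethyl-12-(4-methylfuran-2-yl)dodeca-2,6,10-trien-1-yl]-6-methyl-1,4-phenylene bis(2,2-dimethylpropanoate) | C/C(=C\[C@H](OC(=O)C(C)(C)C)C/C(C)=C/Cc1cc(OC(=O)C(C)(C)C)cc(C)c1OC(=O)C(C)(C)C)CC/C=C(\C)Cc1cc(C)co1 | intermediate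
21 | 2-[(2E,5R,6E,10E)-5-hydroxy-3,7,11-trimethyl-12-(4-methylfuran-2-yl)dodeca-2,6,10-trien-1-yl]-6-methylbenzene-1,4-diol | C/C(=C\[C@H](O)C/C(C)=C/Cc1cc(O)cc(C)c1O)CC/C=C(\C)Cc1cc(C)co1 | target

**Step count and risk**

Total step count: 13. Longest linear sequence: 8 steps (steps 5, 6, 8, 9, 10, 11, 12, 13, from geranyl acetate 8).

The three steps most likely to fail:

Step 12 (the proposed three-component alkenyl-acyloxylation). The risks are β-hydride elimination of the π-allyl intermediate to a conjugated polyene, attack of pivalate at C7, and insufficient enantioselectivity. The fallback uses known chemistry, sets out from alcohol 17 and comes back to the route at target 21. Alcohol 17 is oxidised with MnO2 to enal 18, which is now isolated. Propargylation of 18 with allenylboronic acid pinacol ester under a chiral BINOL-derived phosphoric acid (TRIP, antipode chosen for 4R) gives (4R,5E,9E)-6,10-dimethyl-11-(4-methylfuran-2-yl)undeca-5,9-dien-1-yn-4-ol F1, whose carbinol carbon is C5 of the target. Zirconium-catalysed methylalumination of the terminal alkyne (Me3Al, Cp2ZrCl2, CH2Cl2) gives the E alkenylalane, as its O-dimethylaluminium alkoxide, dimethyl[(1E,4R,5E,9E)-4-(dimethylalumanyloxy)-2,6,10-trimethyl-11-(4-methylfuran-2-yl)undeca-1,5,9-trien-1-yl]alumane F2, which is not isolated. It is cross-coupled with benzylic bromide 3 under Pd(PPh3)4 catalysis to give 2-[(2E,5R,6E,10E)-5-hydroxy-3,7,11-trimethyl-12-(4-methylfuran-2-yl)dodeca-2,6,10-trien-1-yl]-6-methyl-1,4-phenylene bis(2,2-dimethylpropanoate) F3. The LiAlH4 conditions of step 13 then convert F3 into 21.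

Step 4 (hydrozirconation–iodination). The risks are incomplete regiocontrol between the two alkyne carbons and slow attack of the zirconium hydride on the aryl esters. The fallback sets out from bromide 3 and comes back to the route at 20. Zinc insertion (Zn dust, LiCl, THF) gives {[2,5-bis(2,2-dimethylpropanoyloxy)-3-methylphenyl]methyl}zinc bromide F4, which is not isolated. It is coupled, selectively at the carbon–iodine bond and with retention (Pd(PPh3)4, THF, rt), with (1E)-2-bromo-1-iodoprop-1-ene F5, itself made by anti addition of IBr to propyne. This gives 2-[(2E)-3-bromobut-2-en-1-yl]-6-methyl-1,4-phenylene bis(2,2-dimethylpropanoate) F6, in which the halogen position is fixed by construction. F6 replaces 7 in step 12 and gives 20.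

Step 8 (allyl–alkynyl coupling). The risks are SN2′ attack giving the branched isomer and sluggish reaction of the free diol. The fallback sets out from allylic alcohol 9 and comes back to the route at furan 16. MnO2 oxidation of 9 gives (2E,6E)-3,7-dimethyl-8-oxoocta-2,6-dien-1-yl acetate F7. Colvin homologation with lithiated trimethylsilyldiazomethane (THF, −78 °C) gives the terminal enyne (2E,6E)-3,7-dimethylnona-2,6-dien-8-yn-1-yl acetate F8. Sonogashira coupling (PdCl2(PPh3)2, CuI, Et3N) with (2Z)-3-iodo-2-methylprop-2-en-1-ol F9, made from propargyl alcohol by CuI-catalysed addition of MeMgBr and then iodine, gives (2E,6E,10Z)-12-hydroxy-3,7,11-trimethyldodeca-2,6,10-trien-8-yn-1-yl acetate F10. Ph3PAuNTf2-catalysed 5-exo-dig cycloisomerisation of this Z enynol under neutral conditions gives 16.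

**Further compounds**
F1 | step 12 | (4R,5E,9E)-6,10-dimethyl-11-(4-methylfuran-2-yl)undeca-5,9-dien-1-yn-4-ol | C/C(=C\[C@H](O)CC#C)CC/C=C(\C)Cc1cc(C)co1
F2 | step 12 | dimethyl[(1E,4R,5E,9E)-4-(dimethylalumanyloxy)-2,6,10-trimethyl-11-(4-methylfuran-2-yl)undeca-1,5,9-trien-1-yl]alumane | C/C(=C\[C@H](O[Al](C)C)C/C(C)=C/[Al](C)C)CC/C=C(\C)Cc1cc(C)co1
F3 | step 12 | 2-[(2E,5R,6E,10E)-5-hydroxy-3,7,11-trimethyl-12-(4-methylfuran-2-yl)dodeca-2,6,10-trien-1-yl]-6-methyl-1,4-phenylene bis(2,2-dimethylpropanoate) | C/C(=C\[C@H](O)C/C(C)=C/Cc1cc(OC(=O)C(C)(C)C)cc(C)c1OC(=O)C(C)(C)C)CC/C=C(\C)Cc1cc(C)co1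
F4 | step 4 | {[2,5-bis(2,2-dimethylpropanoyloxy)-3-methylphenyl]methyl}zinc bromide | Br[Zn]Cc1cc(OC(=O)C(C)(C)C)cc(C)c1OC(=O)C(C)(C)C
F5 | step 4 | (1E)-2-bromo-1-iodoprop-1-ene | C/C(Br)=C\I
F6 | step 4 | 2-[(2E)-3-bromobut-2-en-1-yl]-6-methyl-1,4-phenylene bis(2,2-dimethylpropanoate) | C/C(Br)=C\Cc1cc(OC(=O)C(C)(C)C)cc(C)c1OC(=O)C(C)(C)C
F7 | step 8 | (2E,6E)-3,7-dimethyl-8-oxoocta-2,6-dien-1-yl acetate | O=C/C(C)=C/CC/C(C)=C/COC(C)=O
F8 | step 8 | (2E,6E)-3,7-dimethylnona-2,6-dien-8-yn-1-yl acetate | C#C/C(C)=C/CC/C(C)=C/COC(C)=O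
F9 | step 8 | (2Z)-3-iodo-2-methylprop-2-en-1-ol | OC/C(C)=C\I
F10 | step 8 | (2E,6E,10Z)-12-hydroxy-3,7,11-trimethyldodeca-2,6,10-trien-8-yn-1-yl acetate | OC/C(C)=C\C#C/C(C)=C/CC/C(C)=C/COC(C)=O
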